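**Retrosynthetic overview**
1. Target 13 ⇐ bis-silyl ether 12 (desilylation) ⇐ cis-(3S,4S)-isoflavan-4-ol 11 (alcohol oxidation).
2. 11 ⇐ isoflavone 9 by an isoflavone-reductase-like asymmetric transfer hydrogenation with dynamic kinetic resolution, which sets C3.
3. 9 ⇐ 6-bromoisoflavone 6 + geranyl bromide 7 (aryl–allyl coupling, placed after the oxidation that the geranyl alkenes would not survive).
4. 6 ⇐ 2'-hydroxychalcone 4 in one flask: oxa-Michael closure to flavanone 5 (chalcone-isomerase-like), then trivalent-iodine 2,3-aryl shift (isoflavone-synthase-like).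
5. 4 ⇐ Claisen–Schmidt union of acetophenone 1 (ring A) and aldehyde 2 (ring B). Ring order: A and B are bought; ring C is closed at O1–C2 and then rearranged.

Assumption: the single stereocentre of the target is C3 with S configuration (C4 > C2 > aryl > H), and 1 is bought as a catalogue compound (otherwise one bromination of 2,4-dihydroxyacetophenone).

**Route**

Step 1
Reactants: 1 1-(5-bromo-2,4-dihydroxyphenyl)ethan-1-one; 2 4-hydroxy-2-methoxybenzaldehyde
Product: 3 (E)-1-(5-bromo-2,4-dihydroxyphenyl)-3-(4-hydroxy-2-methoxyphenyl)prop-2-en-1-one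
Conditions: BF3·OEt2 (0.5 equiv), 1,4-dioxane, rt; then H2O/MeOH
Reagents that add atoms: none
Why: Lewis-acid-mediated Claisen–Schmidt (crossed aldol) condensation proceeds through the boron-chelated enol of the 2-hydroxyacetophenone, so the free phenols need no protection and the E-enone forms under thermodynamic control.

Step 2
Reactants: 3 (E)-1-(5-bromo-2,4-dihydroxyphenyl)-3-(4-hydroxy-2-methoxyphenyl)prop-2-en-1-one
Product: 4 (E)-1-[5-bromo-2-hydroxy-4-(triisopropylsilyloxy)phenyl]-3-[2-methoxy-4-(triisopropylsilyloxy)phenyl]prop-2-en-1-one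
Conditions: TIPSCl (2.3 equiv), imidazole, DMF, 0 °C to rt
Reagents that add atoms: chlorotriisopropylsilane, CC(C)[Si](Cl)(C(C)C)C(C)C
Why: Chemoselective O-silylation: the two non-chelated phenols react, while the carbonyl-chelated 2'-OH needed for ring closure does not react with the bulky silyl chloride.

Step 3
Reactants: 4 (E)-1-[5-bromo-2-hydroxy-4-(triisopropylsilyloxy)phenyl]-3-[2-methoxy-4-(triisopropylsilyloxy)phenyl]prop-2-en-1-one
Product: 6 6-bromo-3-[2-methoxy-4-(triisopropylsilyloxy)phenyl]-7-(triisopropylsilyloxy)-4H-chromen-4-one, via racemic bromoflavanone 5 (not isolated)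
Conditions: TsOH·H2O (10 mol %), MeCN, 80 °C, 2 h; then PhI(OH)OTs (1.2 equiv), 80 °C, 1 h
Reagents that add atoms: none
Why: Proposed new method: acid-catalysed 6-endo oxa-Michael closure gives flavanone 5, whose enol is captured at C3 by the trivalent iodine reagent; departure of iodobenzene drives a 1,2-shift of the electron-rich ring B aryl from C2 to C3 and loss of H-3 gives the isoflavone, while any uncyclised chalcone converges on the same product through the open-chain 1,2-aryl shift; the closest known reactions are the oxidative 2,3-aryl migration of isolated flavanones with PhI(OH)OTs in MeCN and the trivalent-thallium or trivalent-iodine rearrangement of 2'-hydroxychalcones.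

Step 4
Reactants: 6 6-bromo-3-[2-methoxy-4-(triisopropylsilyloxy)phenyl]-7-(triisopropylsilyloxy)-4H-chromen-4-one; 7 geranyl bromide [(2E)-1-bromo-3,7-dimethylocta-2,6-diene]
Product: 9 6-[(2E)-3,7-dimethylocta-2,6-dien-1-yl]-3-[2-methoxy-4-(triisopropylsilyloxy)phenyl]-7-(triisopropylsilyloxy)-4H-chromen-4-one, via aryl pinacol boronate 8 (not isolated)
Conditions: B2pin2 (1.1 equiv), PdCl2(dppf) (5 mol %), KOAc, 1,4-dioxane, 90 °C; then 7 (1.5 equiv), Pd(PPh3)4 (5 mol %), 2 M aq. K2CO3, 60 °C
Reagents that add atoms: none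
Why: Miyaura borylation followed in the same flask by Suzuki–Miyaura coupling with the allylic bromide: the π-allyl palladium species from 7 couples at its unsubstituted terminus and keeps the 2E geometry, which the reversed pairing (aryl bromide with a geranylboronate) tends to scramble.

Step 5
Reactants: 9 6-[(2E)-3,7-dimethylocta-2,6-dien-1-yl]-3-[2-methoxy-4-(triisopropylsilyloxy)phenyl]-7-(triisopropylsilyloxy)-4H-chromen-4-one
Product: 11 (3S,4S)-6-[(2E)-3,7-dimethylocta-2,6-dien-1-yl]-3-[2-methoxy-4-(triisopropylsilyloxy)phenyl]-7-(triisopropylsilyloxy)chroman-4-ol (3,4-cis), via racemic isoflavanone 10 (not isolated)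
Conditions: RuCl[(S,S)-TsDPEN](p-cymene) (5 mol %), HCO2H/Et3N (5:2), EtOAc, 40 °C
Reagents that add atoms: none
Why: Noyori–Ikariya asymmetric transfer hydrogenation cascade: ruthenium hydride first adds 1,4 to the chromone to give ketone 10, which racemises at C3 through its enol in the formate medium while the (S,S) catalyst delivers hydride to C4 anti to the aryl group of the (3S) enantiomer only, so dynamic kinetic resolution sets C3 as S and C4 as S (cis); the geranyl alkenes are not reduced.

Step 6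
Reactants: 11 (3S,4S)-6-[(2E)-3,7-dimethylocta-2,6-dien-1-yl]-3-[2-methoxy-4-(triisopropylsilyloxy)phenyl]-7-(triisopropylsilyloxy)chroman-4-ol
Product: 12 (3S)-6-[(2E)-3,7-dimethylocta-2,6-dien-1-yl]-3-[2-methoxy-4-(triisopropylsilyloxy)phenyl]-7-(triisopropylsilyloxy)chroman-4-one
Conditions: Dess–Martin periodinane (1.3 equiv), CH2Cl2, 0 °C, 30 min; cold Na2S2O3/NaHCO3 wash
Reagents that add atoms: none
Why: Dess–Martin oxidation of the benzylic alcohol is fast and base-free and leaves alkenes and silyl ethers alone, so the carbinol centre is erased while the enolisable C3 centre stays S.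

Step 7
Reactants: 12 (3S)-6-[(2E)-3,7-dimethylocta-2,6-dien-1-yl]-3-[2-methoxy-4-(triisopropylsilyloxy)phenyl]-7-(triisopropylsilyloxy)chroman-4-one
Product: 13 (3S)-6-[(2E)-3,7-dimethylocta-2,6-dien-1-yl]-7-hydroxy-3-(4-hydroxy-2-methoxyphenyl)chroman-4-one
Conditions: HF·pyridine, THF, 0 °C to rt; pH 7 phosphate buffer work-up
Reagents that add atoms: none
Why: Fluoride desilylation under mildly acidic, base-free conditions frees both phenols without enolising the α-aryl ketone (C3 stays S) and without protonating the geranyl alkenes.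

**Compound list**
1 | 1-(5-bromo-2,4-dihydroxyphenyl)ethan-1-one | CC(=O)c1cc(Br)c(O)cc1O | starting material
2 | 4-hydroxy-2-methoxybenzaldehyde | COc1cc(O)ccc1C=O | starting material
3 | (E)-1-(5-bromo-2,4-dihydroxyphenyl)-3-(4-hydroxy-2-methoxyphenyl)prop-2-en-1-one | COc1cc(O)ccc1/C=C/C(=O)c1cc(Br)c(O)cc1O | intermediate
4 | (E)-1-[5-bromo-2-hydroxy-4-(triisopropylsilyloxy)phenyl]-3-[2-methoxy-4-(triisopropylsilyloxy)phenyl]prop-2-en-1-one | COc1cc(O[Si](C(C)C)(C(C)C)C(C)C)ccc1/C=C/C(=O)c1cc(Br)c(O[Si](C(C)C)(C(C)C)C(C)C)cc1O | intermediate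
5 | racemic 6-bromo-2-[2-methoxy-4-(triisopropylsilyloxy)phenyl]-7-(triisopropylsilyloxy)chroman-4-one | COc1cc(O[Si](C(C)C)(C(C)C)C(C)C)ccc1C1CC(=O)c2cc(Br)c(O[Si](C(C)C)(C(C)C)C(C)C)cc2O1 | intermediate (not isolated)
6 | 6-bromo-3-[2-methoxy-4-(triisopropylsilyloxy)phenyl]-7-(triisopropylsilyloxy)-4H-chromen-4-one | COc1cc(O[Si](C(C)C)(C(C)C)C(C)C)ccc1-c1coc2cc(O[Si](C(C)C)(C(C)C)C(C)C)c(Br)cc2c1=O | intermediate
7 | geranyl bromide, (2E)-1-bromo-3,7-dimethylocta-2,6-diene | CC(C)=CCC/C(C)=C/CBr | starting material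
8 | 3-[2-methoxy-4-(triisopropylsilyloxy)phenyl]-6-(4,4,5,5-tetramethyl-1,3,2-dioxaborolan-2-yl)-7-(triisopropylsilyloxy)-4H-chromen-4-one | COc1cc(O[Si](C(C)C)(C(C)C)C(C)C)ccc1-c1coc2cc(O[Si](C(C)C)(C(C)C)C(C)C)c(B3OC(C)(C)C(C)(C)O3)cc2c1=O | intermediate (not isolated)
9 | 6-[(2E)-3,7-dimethylocta-2,6-dien-1-yl]-3-[2-methoxy-4-(triisopropylsilyloxy)phenyl]-7-(triisopropylsilyloxy)-4H-chromen-4-one | COc1cc(O[Si](C(C)C)(C(C)C)C(C)C)ccc1-c1coc2cc(O[Si](C(C)C)(C(C)C)C(C)C)c(C/C=C(\C)CCC=C(C)C)cc2c1=O | intermediate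
10 | racemic 6-[(2E)-3,7-dimethylocta-2,6-dien-1-yl]-3-[2-methoxy-4-(triisopropylsilyloxy)phenyl]-7-(triisopropylsilyloxy)chroman-4-one | COc1cc(O[Si](C(C)C)(C(C)C)C(C)C)ccc1C1COc2cc(O[Si](C(C)C)(C(C)C)C(C)C)c(C/C=C(\C)CCC=C(C)C)cc2C1=O | intermediate (not isolated)
11 | (3S,4S)-6-[(2E)-3,7-dimethylocta-2,6-dien-1-yl]-3-[2-methoxy-4-(triisopropylsilyloxy)phenyl]-7-(triisopropylsilyloxy)chroman-4-ol | COc1cc(O[Si](C(C)C)(C(C)C)C(C)C)ccc1[C@H]1COc2cc(O[Si](C(C)C)(C(C)C)C(C)C)c(C/C=C(\C)CCC=C(C)C)cc2[C@H]1O | intermediate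
12 | (3S)-6-[(2E)-3,7-dimethylocta-2,6-dien-1-yl]-3-[2-methoxy-4-(triisopropylsilyloxy)phenyl]-7-(triisopropylsilyloxy)chroman-4-one | COc1cc(O[Si](C(C)C)(C(C)C)C(C)C)ccc1[C@H]1COc2cc(O[Si](C(C)C)(C(C)C)C(C)C)c(C/C=C(\C)CCC=C(C)C)cc2C1=O | intermediate
13 | (3S)-6-[(2E)-3,7-dimethylocta-2,6-dien-1-yl]-7-hydroxy-3-(4-hydroxy-2-methoxyphenyl)chroman-4-one | COc1cc(O)ccc1[C@H]1COc2cc(O)c(C/C=C(\C)CCC=C(C)C)cc2C1=O | target

**Step count and risks**
Total steps: 7. Longest linear sequence: 7 steps (1 or 2 to 13).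

Most likely to fail:

Step 3 (one-flask ring closure and aryl shift). The hot sulfonic acid may strip a silyl ether, the chalcone–flavanone equilibrium may be incomplete, and the trivalent iodine reagent may attack the electron-rich ring B or give some flavone. The fallback sets out from 4 and comes back at 6. It uses the open-chain rearrangement instead, with ring C closed only after the shift: trivalent thallium nitrate, Tl(NO3)3·3H2O, in MeOH/HC(OMe)3 at rt converts 4 into the acetal racemic 1-[5-bromo-2-hydroxy-4-(triisopropylsilyloxy)phenyl]-3,3-dimethoxy-2-[2-methoxy-4-(triisopropylsilyloxy)phenyl]propan-1-one F1. Warming F1 with catalytic PPTS in toluene at 80 °C closes the pyranone with loss of methanol to give 6.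

Step 4 (borylation and geranylation next to a bulky silyl ether). The hindered bromide may borylate sluggishly, the boronate may protodeboronate, and aqueous carbonate may loosen the 7-silyl ether. The fallback sets out from 6 and comes back at 11. The bromide is carried through the transfer hydrogenation first (conditions of step 5), giving racemic 6-bromo-3-[2-methoxy-4-(triisopropylsilyloxy)phenyl]-7-(triisopropylsilyloxy)chroman-4-one F2, which is not isolated, and then (3S,4S)-6-bromo-3-[2-methoxy-4-(triisopropylsilyloxy)phenyl]-7-(triisopropylsilyloxy)chroman-4-ol F3. With no carbonyl left, F3 is treated with t-BuLi (3.2 equiv, THF, −78 °C; the first equivalent deprotonates the alcohol), then CuBr·SMe2 and geranyl bromide 7. SN2 allylation of the aryl copper species gives 11 with the 2E geometry retained. The risk to watch is silyl migration from oxygen to the lithiated carbon, which is minimised by immediate transmetalation to copper at −78 °C.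

Step 5 (reduction cascade that sets C3). The ruthenium hydride may not reduce the hindered, fully protected chromone C=C, or the selectivity of the resolution may be low. The fallback sets out from 9 and comes back at 12, bypassing 11. It sets C3 by enantioselective protonation: Li[HB(s-Bu)3] in THF at −78 °C adds hydride 1,4, and Me3SiCl traps the enolate as the silyl enol ether 6-[(2E)-3,7-dimethylocta-2,6-dien-1-yl]-3-[2-methoxy-4-(triisopropylsilyloxy)phenyl]-7-(triisopropylsilyloxy)-4-(trimethylsilyloxy)-2H-chromene F4. F4 is then protonated at C3 with a chiral BINOL-derived N-triflyl thiophosphoramide (5 mol %) and phenol as the stoichiometric proton source in toluene at low temperature. The catalyst enantiomer that gives the (3S) ketone is chosen by a test run, and the product is 12.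

Further compounds
F1 | step 3 | racemic 1-[5-bromo-2-hydroxy-4-(triisopropylsilyloxy)phenyl]-3,3-dimethoxy-2-[2-methoxy-4-(triisopropylsilyloxy)phenyl]propan-1-one | COc1cc(O[Si](C(C)C)(C(C)C)C(C)C)ccc1C(C(OC)OC)C(=O)c1cc(Br)c(O[Si](C(C)C)(C(C)C)C(C)C)cc1O
F2 | step 4 | racemic 6-bromo-3-[2-methoxy-4-(triisopropylsilyloxy)phenyl]-7-(triisopropylsilyloxy)chroman-4-one | COc1cc(O[Si](C(C)C)(C(C)C)C(C)C)ccc1C1COc2cc(O[Si](C(C)C)(C(C)C)C(C)C)c(Br)cc2C1=O
F3 | step 4 | (3S,4S)-6-bromo-3-[2-methoxy-4-(triisopropylsilyloxy)phenyl]-7-(triisopropylsilyloxy)chroman-4-ol | COc1cc(O[Si](C(C)C)(C(C)C)C(C)C)ccc1[C@H]1COc2cc(O[Si](C(C)C)(C(C)C)C(C)C)c(Br)cc2[C@H]1O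
F4 | step 5 | 6-[(2E)-3,7-dimethylocta-2,6-dien-1-yl]-3-[2-methoxy-4-(triisopropylsilyloxy)phenyl]-7-(triisopropylsilyloxy)-4-(trimethylsilyloxy)-2H-chromene | COc1cc(O[Si](C(C)C)(C(C)C)C(C)C)ccc1C1=C(O[Si](C)(C)C)c2cc(C/C=C(\C)CCC=C(C)C)c(O[Si](C(C)C)(C(C)C)C(C)C)cc2OC1
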